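The route rests on cutting C4–C5 in ring A, and with it C9–C10 in ring B, which unfolds the trans-decalin into an acyclic (E,E)-diene. The feature exploited is the carboxyl-bearing quaternary C4 beside ring-fusion carbon C5: a temporary C3 ketone turns C4 into an electrophilic radical under Mn(OAc)3/Cu(OAc)2. In one operation two 6-endo closures build rings A and B, set C4, C5, C9 and C10, and leave the C8(17) methylene. A (−)-8-phenylmenthyl ester at C19 selects the radical face. The precursor is a farnesol-derived chain whose C13 carbinol, set by Sharpless epoxidation, is saturated and so halts the cascade, joined to a 2-methylacetoacetate.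

Key step: step 8

Remark (assumption): labdane numbering is used throughout (C4 = carboxyl-bearing quaternary carbon, C5/C10 = ring fusion, C13 = side-chain carbinol, TBS = tert-butyldimethylsilyl). The auxiliary enantiomer is chosen on the assumption that the C4 radical reacts in its non-chelated sickle conformer, the same conformer that accounts for the axial ester.

Step 1
Reactants: 1 (2E,6E)-farnesol
Product: 2 (2R,3R)-2,3-epoxyfarnesol
Conditions: Ti(OiPr)4 (10 mol %), D-(−)-diethyl tartrate (12 mol %), t-BuOOH (decane), 4 Å molecular sieves, CH2Cl2, −20 °C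
Reagents that add atoms: tert-butyl hydroperoxide, CC(C)(C)OO
Why: Katsuki–Sharpless asymmetric epoxidation: the titanium tartrate catalyst binds the allylic hydroxyl, so only the C2=C3 alkene reacts, and D-(−)-tartrate gives the (2R,3R)-epoxide, whose tertiary C–O bond becomes the (13R)-carbinol of the target.

Step 2
Reactants: 2 (2R,3R)-2,3-epoxyfarnesol
Product: 3 (3R,6E)-3,7,11-trimethyldodeca-6,10-diene-1,3-diol
Conditions: NaAlH2(OCH2CH2OMe)2 (Red-Al), THF, 0 to 23 °C; aqueous work-up
Reagents that add atoms: none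
Why: Directed reductive opening of a 2,3-epoxy alcohol: the alkoxyaluminate delivers hydride to the secondary, less hindered C2, so the 1,3-diol forms and the tertiary C3–O bond keeps its configuration.

Step 3
Reactants: 3 (3R,6E)-3,7,11-trimethyldodeca-6,10-diene-1,3-diol
Product: 4 (3R,6E)-1,3-bis(TBS-oxy)-3,7,11-trimethyldodeca-6,10-diene
Conditions: TBSOTf (2.5 equiv), 2,6-lutidine, CH2Cl2, 0 to 23 °C
Reagents that add atoms: tert-butyldimethylsilyl triflate, CC(C)(C)[Si](C)(C)OS(=O)(=O)C(F)(F)F
Why: Silylation with a silyl triflate and a hindered pyridine base is reactive enough for the tertiary hydroxyl, and masking that oxygen later prevents it from capturing C8 in the key step.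

Step 4
Reactants: 4 (3R,6E)-1,3-bis(TBS-oxy)-3,7,11-trimethyldodeca-6,10-diene
Product: 5 (2E,6E,10R)-10,12-bis(TBS-oxy)-2,6,10-trimethyldodeca-2,6-dien-1-ol
Conditions: SeO2 (cat.), t-BuOOH, CH2Cl2, 0 to 23 °C, stopped at partial conversion
Reagents that add atoms: SeO2, O=[Se]=O (oxygen carrier); tert-butyl hydroperoxide, CC(C)(C)OO (terminal oxidant)
Why: Riley allylic oxidation (ene reaction, then [2,3]-sigmatropic shift) run with catalytic SeO2 prefers the terminal, least hindered trisubstituted alkene and its (E)-methyl group, which gives the (E)-allylic alcohol; no stereocenter is formed.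

Step 5
Reactants: 5 (2E,6E,10R)-10,12-bis(TBS-oxy)-2,6,10-trimethyldodeca-2,6-dien-1-ol
Product: 6 (2E,6E,10R)-1-bromo-10,12-bis(TBS-oxy)-2,6,10-trimethyldodeca-2,6-diene
Conditions: CBr4, PPh3, CH2Cl2, −20 to 0 °C
Reagents that add atoms: carbon tetrabromide, BrC(Br)(Br)Br
Why: Appel reaction: SN2 displacement of the oxyphosphonium ion by bromide under neutral conditions keeps the (E)-alkene and both silyl ethers.

Step 6
Reactants: 7 (−)-8-phenylmenthol, (1R,2S,5R); 8 methyl 2-methyl-3-oxobutanoate
Product: 9 (−)-8-phenylmenthyl 2-methyl-3-oxobutanoate (mixture of C2 epimers)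
Conditions: DMAP (0.3 equiv), toluene, reflux, removal of MeOH
Reagents that add atoms: none
Why: DMAP-catalysed transesterification of a β-keto ester, which runs through the acylketene and therefore accepts the hindered secondary alcohol; the auxiliary stereocenters are not touched.

Step 7
Reactants: 9 (−)-8-phenylmenthyl 2-methyl-3-oxobutanoate; 6 (2E,6E,10R)-1-bromo-10,12-bis(TBS-oxy)-2,6,10-trimethyldodeca-2,6-diene
Product: 11 (−)-8-phenylmenthyl (6E,10E,14R)-14,16-bis(TBS-oxy)-2,6,10,14-tetramethyl-3-oxohexadeca-6,10-dienoate (mixture of C2 epimers), via sodium lithium dianion 10 (not isolated)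
Conditions: NaH, THF, 0 °C; n-BuLi, 0 °C; then 6, 0 °C; aqueous work-up
Reagents that add atoms: none
Why: γ-Alkylation of a β-keto ester dianion: the more basic terminal carbanion attacks the primary allylic bromide by SN2, which joins C1 to C2 with retention of the (E)-alkene, and the epimers at the future C4 are of no consequence because that carbon becomes planar in step 8.

Step 8
Reactants: 11 (−)-8-phenylmenthyl (6E,10E,14R)-14,16-bis(TBS-oxy)-2,6,10,14-tetramethyl-3-oxohexadeca-6,10-dienoate
Product: 12 (−)-8-phenylmenthyl (13R)-13,15-bis(TBS-oxy)-3-oxolabd-8(17)-en-19-oate (5α-H, 9α-H, 10β-methyl, axial 4β-ester)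
Conditions: Mn(OAc)3·2H2O (2.2 equiv), Cu(OAc)2·H2O (1.0 equiv), degassed AcOH (0.05 M), 23 °C
Reagents that add atoms: none
Why: Mn(OAc)3 (trivalent manganese) oxidises the enolised β-keto ester to the electrophilic C4 radical, which adds to C5 of the C5=C10 alkene (6-endo, ring A, new C4–C5 bond); the tertiary C10 radical then adds to C9 of the C8=C9 alkene (6-endo, ring B), and Cu(OAc)2 oxidises the tertiary C8 radical through an alkylcopper species that loses a C17 hydrogen to give the 8(17)-methylene. The closest known reaction type is the manganese triacetate/copper diacetate oxidative free-radical polyene cyclisation of α-methyl β-keto esters, used here in its auxiliary-controlled 8-phenylmenthyl ester form. C4: the phenyl ring of the auxiliary stacks over one face of the planar C19–C4–C3 system, so C5 should bond to the open Re face, and the conformer with the C4 methyl syn to the C3 oxygen places the ester axial (β). C5 and C10: the (E)-C5=C10 geometry and a chair–chair fold give the trans ring fusion with C20 cis to the axial ester, and C9: the (E)-C8=C9 geometry puts the C11 chain equatorial (β). The 6-endo over 5-exo preference is secured by the methyl groups on the proximal alkene carbons C10 and C8 and by the in-ring C3 carbonyl. The cascade stops after ring B because C13 is saturated, the silyl ether on the C13 oxygen prevents capture of C8 as an 8,13-ether, and the copper-mediated elimination favours the least hindered C17–H.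

Step 9
Reactants: 12 (−)-8-phenylmenthyl (13R)-13,15-bis(TBS-oxy)-3-oxolabd-8(17)-en-19-oate
Product: 13 (13R)-13,15-bis(TBS-oxy)labd-8(17)-ene-3β,19-diol
Conditions: LiAlH4 (excess), THF, 0 °C to reflux; aqueous work-up
Reagents that add atoms: none
Why: Hydride reduction: LiAlH4 attacks the C3 ketone from the α face (the β face is blocked by the axial C19 and C20 groups) to give the equatorial 3β-alkoxide, which helps to deliver hydride to the neighbouring hindered ester and releases the auxiliary for re-use.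

Step 10
Reactants: 13 (13R)-13,15-bis(TBS-oxy)labd-8(17)-ene-3β,19-diol
Product: 14 3β,19-cyclic thionocarbonate of 13
Conditions: 1,1'-thiocarbonyldiimidazole, DMAP (cat.), toluene, 80 °C
Reagents that add atoms: 1,1'-thiocarbonyldiimidazole, S=C(n1ccnc1)n1ccnc1
Why: Thiocarbonyl transfer to a 1,3-diol: the equatorial 3β-oxygen and the axial C19 oxygen are gauche and close a six-membered thionocarbonate, while no other free hydroxyl is present.

Step 11
Reactants: 14 3β,19-cyclic thionocarbonate of 13
Product: 16 (13R)-13,15-bis(TBS-oxy)labd-8(17)-en-19-ol, via S-tributylstannyl thiolcarbonate 15 (not isolated)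
Conditions: Bu3SnH, AIBN (cat.), toluene, reflux; then 1 M NaOH, THF, 23 °C
Reagents that add atoms: none
Why: Barton–McCombie deoxygenation of a cyclic thionocarbonate: the stannyl radical adds to sulfur and the adduct fragments toward the more stable secondary C3 radical rather than the primary neopentyl C19 radical, and base then hydrolyses the remaining thiolcarbonate to the C19 alcohol.

Step 12
Reactants: 16 (13R)-13,15-bis(TBS-oxy)labd-8(17)-en-19-ol
Product: 17 (13R)-labd-8(17)-ene-13,15,19-triol
Conditions: Bu4NF, THF, 50 °C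
Reagents that add atoms: none
Why: Fluoride-induced desilylation driven by the strong Si–F bond removes both silyl ethers under non-acidic conditions, so the 8(17)-alkene and the tertiary carbinol are not endangered.

Step 13
Reactants: 17 (13R)-labd-8(17)-ene-13,15,19-triol
Product: 19 (4S,5R,9S,10R,13R)-13-hydroxylabd-8(17)-ene-15,19-dioic acid (target), via 15,19-dialdehyde 18 (not isolated)
Conditions: Dess–Martin periodinane, CH2Cl2, 0 to 23 °C; filter, concentrate; then NaClO2, NaH2PO4, 2-methyl-2-butene, t-BuOH/H2O, 23 °C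
Reagents that add atoms: sodium chlorite, [Na+].[O-]Cl=O
Why: Dess–Martin oxidation takes both primary alcohols (also the neopentyl C19) to aldehydes and leaves the tertiary C13 hydroxyl, and Pinnick oxidation with a chlorine scavenger then gives both acids without touching the alkene or any stereocenter.

Compound list
1 | (2E,6E)-farnesol | CC(C)=CCC/C(C)=C/CC/C(C)=C/CO | starting material
2 | (2R,3R)-2,3-epoxyfarnesol | CC(C)=CCC/C(C)=C/CC[C@@]1(C)O[C@@H]1CO | intermediate
3 | (3R,6E)-3,7,11-trimethyldodeca-6,10-diene-1,3-diol | CC(C)=CCC/C(C)=C/CC[C@@](C)(O)CCO | intermediate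
4 | (3R,6E)-1,3-bis(TBS-oxy)-3,7,11-trimethyldodeca-6,10-diene | CC(C)=CCC/C(C)=C/CC[C@@](C)(O[Si](C)(C)C(C)(C)C)CCO[Si](C)(C)C(C)(C)C | intermediate
5 | (2E,6E,10R)-10,12-bis(TBS-oxy)-2,6,10-trimethyldodeca-2,6-dien-1-ol | OC/C(C)=C/CC/C(C)=C/CC[C@@](C)(O[Si](C)(C)C(C)(C)C)CCO[Si](C)(C)C(C)(C)C | intermediate
6 | (2E,6E,10R)-1-bromo-10,12-bis(TBS-oxy)-2,6,10-trimethyldodeca-2,6-diene | BrC/C(C)=C/CC/C(C)=C/CC[C@@](C)(O[Si](C)(C)C(C)(C)C)CCO[Si](C)(C)C(C)(C)C | intermediate
7 | (−)-8-phenylmenthol, (1R,2S,5R)-5-methyl-2-(2-phenylpropan-2-yl)cyclohexan-1-ol | O[C@@H]1C[C@H](C)CC[C@H]1C(C)(C)c2ccccc2 | starting material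
8 | methyl 2-methyl-3-oxobutanoate | CC(=O)C(C)C(=O)OC | starting material
9 | (−)-8-phenylmenthyl 2-methyl-3-oxobutanoate (C2 epimers) | CC(=O)C(C)C(=O)O[C@@H]1C[C@H](C)CC[C@H]1C(C)(C)c2ccccc2 | intermediate
10 | sodium lithium dianion of 9 | [Na+].[Li+].C=C([O-])C(C)=C([O-])O[C@@H]1C[C@H](C)CC[C@H]1C(C)(C)c2ccccc2 | intermediate (not isolated)
11 | (−)-8-phenylmenthyl (6E,10E,14R)-14,16-bis(TBS-oxy)-2,6,10,14-tetramethyl-3-oxohexadeca-6,10-dienoate (C2 epimers) | CC(C(=O)O[C@@H]1C[C@H](C)CC[C@H]1C(C)(C)c2ccccc2)C(=O)CC/C(C)=C/CC/C(C)=C/CC[C@@](C)(O[Si](C)(C)C(C)(C)C)CCO[Si](C)(C)C(C)(C)C | intermediate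
12 | (−)-8-phenylmenthyl (13R)-13,15-bis(TBS-oxy)-3-oxolabd-8(17)-en-19-oate | C=C1CC[C@@H]2[C@](C)(CCC(=O)[C@]2(C)C(=O)O[C@@H]3C[C@H](C)CC[C@H]3C(C)(C)c4ccccc4)[C@H]1CC[C@@](C)(O[Si](C)(C)C(C)(C)C)CCO[Si](C)(C)C(C)(C)C | intermediate
13 | (13R)-13,15-bis(TBS-oxy)labd-8(17)-ene-3β,19-diol | C=C1CC[C@@H]2[C@](C)(CC[C@H](O)[C@]2(C)CO)[C@H]1CC[C@@](C)(O[Si](C)(C)C(C)(C)C)CCO[Si](C)(C)C(C)(C)C | intermediate
14 | 3β,19-cyclic thionocarbonate of 13 | C=C1CC[C@@H]2[C@](C)(CC[C@@H]3OC(=S)OC[C@]23C)[C@H]1CC[C@@](C)(O[Si](C)(C)C(C)(C)C)CCO[Si](C)(C)C(C)(C)C | intermediate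
15 | 19-O-[(tributylstannylsulfanyl)carbonyl] derivative of 16 | C=C1CC[C@@H]2[C@](C)(CCC[C@]2(C)COC(=O)S[Sn](CCCC)(CCCC)CCCC)[C@H]1CC[C@@](C)(O[Si](C)(C)C(C)(C)C)CCO[Si](C)(C)C(C)(C)C | intermediate (not isolated)
16 | (13R)-13,15-bis(TBS-oxy)labd-8(17)-en-19-ol | C=C1CC[C@@H]2[C@](C)(CCC[C@]2(C)CO)[C@H]1CC[C@@](C)(O[Si](C)(C)C(C)(C)C)CCO[Si](C)(C)C(C)(C)C | intermediate
17 | (13R)-labd-8(17)-ene-13,15,19-triol | C=C1CC[C@@H]2[C@](C)(CCC[C@]2(C)CO)[C@H]1CC[C@@](C)(O)CCO | intermediate
18 | (13R)-13-hydroxylabd-8(17)-ene-15,19-dial | C=C1CC[C@@H]2[C@](C)(CCC[C@]2(C)C=O)[C@H]1CC[C@@](C)(O)CC=O | intermediate (not isolated)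
19 | (4S,5R,9S,10R,13R)-13-hydroxylabd-8(17)-ene-15,19-dioic acid | C=C1CC[C@@H]2[C@](C)(CCC[C@]2(C)C(=O)O)[C@H]1CC[C@@](C)(O)CC(=O)O | target

Total step count: 13. Longest linear sequence: 12 (steps 1–5 and 7–13, from farnesol); step 6 is a one-step side branch.

Steps most likely to fail

Step 8. Several processes may go wrong here. The auxiliary may shield the radical face incompletely. The C10 radical may be oxidised before ring B closes. Elimination may run toward C7 or C9 instead of C17. The primary silyl ether may be lost slowly in acetic acid.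
The fallback replaces oxidative generation and copper termination by a group-transfer cascade at low temperature in a neutral solvent. It sets out from 11, which is treated with NaH and PhSeCl in THF to give the α-phenylselanyl β-keto ester F1. Irradiation, or Et3B/air initiation, in toluene at low temperature should trigger the same C4–C5 and C9–C10 closures. Transfer of the phenylselanyl group to the less hindered α face of C8 should then give the 8α-phenylselanyl labdane keto ester F2. Oxidation with H2O2/pyridine and selenoxide syn-elimination toward the freely rotating C17 methyl returns the route at 12.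

Step 11. The thionocarbonate adduct may fragment toward C19 instead of C3, or the thiolcarbonate may hydrolyse incompletely.
The fallback removes the C3 oxygen while C19 is still an ester, so that only one C–O bond can break. It sets out from 12.
- NaBH4 in MeOH/THF reduces only the ketone, from the α face, to the 3β-hydroxy ester F3.
- 1,1'-Thiocarbonyldiimidazole gives the 3β-imidazolylthiocarbonyl derivative F4.
- Bu3SnH/AIBN gives the 3-deoxy ester F5.
- LiAlH4 in refluxing THF cleaves the auxiliary ester, which returns the route at 16.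

Step 4. Allylic positions of the internal alkene may be oxidised in competition, the product may be over-oxidised to the enal, and conversion may be low.
The fallback exchanges C–H oxidation for alkene exchange and sets out from 4. Cross metathesis with methacrolein (second-generation Hoveyda–Grubbs catalyst, CH2Cl2, reflux) should engage only the terminal isopropylidene group. This should give the (2E,6E,10R)-10,12-bis(TBS-oxy)-2,6,10-trimethyldodeca-2,6-dienal F6. Luche reduction (NaBH4, CeCl3·7H2O, MeOH, 0 °C) returns the route at 5.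

Further compounds
F1 | step 8 | (−)-8-phenylmenthyl (6E,10E,14R)-14,16-bis(TBS-oxy)-2,6,10,14-tetramethyl-3-oxo-2-(phenylselanyl)hexadeca-6,10-dienoate (C2 epimers) | CC([Se]c1ccccc1)(C(=O)O[C@@H]2C[C@H](C)CC[C@H]2C(C)(C)c3ccccc3)C(=O)CC/C(C)=C/CC/C(C)=C/CC[C@@](C)(O[Si](C)(C)C(C)(C)C)CCO[Si](C)(C)C(C)(C)C
F2 | step 8 | (−)-8-phenylmenthyl (13R)-13,15-bis(TBS-oxy)-3-oxo-8α-(phenylselanyl)labdan-19-oate | C[C@@]1([Se]c5ccccc5)CC[C@@H]2[C@](C)(CCC(=O)[C@]2(C)C(=O)O[C@@H]3C[C@H](C)CC[C@H]3C(C)(C)c4ccccc4)[C@H]1CC[C@@](C)(O[Si](C)(C)C(C)(C)C)CCO[Si](C)(C)C(C)(C)C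
F3 | step 11 | (−)-8-phenylmenthyl (13R)-13,15-bis(TBS-oxy)-3β-hydroxylabd-8(17)-en-19-oate | C=C1CC[C@@H]2[C@](C)(CC[C@H](O)[C@]2(C)C(=O)O[C@@H]3C[C@H](C)CC[C@H]3C(C)(C)c4ccccc4)[C@H]1CC[C@@](C)(O[Si](C)(C)C(C)(C)C)CCO[Si](C)(C)C(C)(C)C
F4 | step 11 | (−)-8-phenylmenthyl (13R)-13,15-bis(TBS-oxy)-3β-(imidazol-1-ylthiocarbonyloxy)labd-8(17)-en-19-oate | C=C1CC[C@@H]2[C@](C)(CC[C@H](OC(=S)n5ccnc5)[C@]2(C)C(=O)O[C@@H]3C[C@H](C)CC[C@H]3C(C)(C)c4ccccc4)[C@H]1CC[C@@](C)(O[Si](C)(C)C(C)(C)C)CCO[Si](C)(C)C(C)(C)C
F5 | step 11 | (−)-8-phenylmenthyl (13R)-13,15-bis(TBS-oxy)labd-8(17)-en-19-oate | C=C1CC[C@@H]2[C@](C)(CCC[C@]2(C)C(=O)O[C@@H]3C[C@H](C)CC[C@H]3C(C)(C)c4ccccc4)[C@H]1CC[C@@](C)(O[Si](C)(C)C(C)(C)C)CCO[Si](C)(C)C(C)(C)C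
F6 | step 4 | (2E,6E,10R)-10,12-bis(TBS-oxy)-2,6,10-trimethyldodeca-2,6-dienal | O=C/C(C)=C/CC/C(C)=C/CC[C@@](C)(O[Si](C)(C)C(C)(C)C)CCO[Si](C)(C)C(C)(C)C
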